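**Plan**

- Retrosynthesis: the hydroquinone is traced back through its para-quinone to a 1‑(methoxymethoxy)‑4‑methoxy arene, the angelate C–O bond is cut, and then the C2–C3 bond of the hepta‑1,5‑diene chain (styrene carbon to carbinol carbon) is cut.
- Enabling feature: C3 carries only H, O, the C4 methylene and the sp2 carbon C2 of the 1,1‑disubstituted styrene. C3 therefore maps onto the O–CH2 carbon of 4‑methylpent‑3‑en‑1‑ol (two enantiotopic hydrogens) and C2 onto a 1‑arylvinyl boronic ester. The two are united by lithiation–borylation, a stereospecific 1,2‑metalate rearrangement.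
- Forward: the benzene ring (the only ring) is bought and elaborated by Dakin oxidation, MOM protection, ortho‑lithiation/acetylation, enol triflate formation and Miyaura borylation. The vinyl boronate is joined to the lithiated triisopropylbenzoate (TIB ester), the C–B bond is oxidised, the alcohol is angeloylated, and CAN/dithionite unveils the hydroquinone; no ring is formed.
- Stereochemistry: the single (S) centre comes from (+)-sparteine‑controlled deprotonation and is carried through retention (C–B formation), inversion (1,2‑shift) and retention (oxidation). The (Z)‑angelate geometry is bought with angelic acid and kept by avoiding nucleophilic acylation catalysts.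

Key step: step 7

Assumption: (+)-sparteine is taken as the purchasable chiral diamine (the (+)-sparteine surrogate would serve equally), and in step 9 both quinone oxygens are taken to come from water by ipso attack.

**Route**

Step 1
Reactants: 1 2,4-dimethoxy-3-methylbenzaldehyde
Product: 3 2,4-dimethoxy-3-methylphenol, via 2,4-dimethoxy-3-methylphenyl formate 2 (not isolated)
Conditions: mCPBA, CH2Cl2, 0 °C → rt; then K2CO3 (cat.), MeOH, rt
Reagents that add atoms: mCPBA, O=C(OO)c1cccc(Cl)c1
Why: Baeyer–Villiger (Dakin-type) oxidation in which the electron-rich 2,4-dimethoxyaryl group should migrate to oxygen in preference to hydride, followed by methanolysis of formate 2, exchanges the formyl carbon for the phenolic oxygen that later sits next to the side chain.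

Step 2
Reactants: 3 2,4-dimethoxy-3-methylphenol
Product: 4 2,4-dimethoxy-1-(methoxymethoxy)-3-methylbenzene
Conditions: MOMCl, i-Pr2NEt, CH2Cl2, 0 °C → rt
Reagents that add atoms: chloromethyl methyl ether, COCCl
Why: O-alkylation of the phenol (Williamson-type) installs a MOM ether that protects the phenol and is the strongest ortho-directing group on the ring for step 3.

Step 3
Reactants: 4 2,4-dimethoxy-1-(methoxymethoxy)-3-methylbenzene
Product: 6 1-[3,5-dimethoxy-2-(methoxymethoxy)-4-methylphenyl]ethan-1-one, via aryllithium 5 (not isolated)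
Conditions: n-BuLi, TMEDA, THF, 0 °C; then MeC(O)N(OMe)Me, −78 → 0 °C; aq. NH4Cl
Reagents that add atoms: N-methoxy-N-methylacetamide, CC(=O)N(C)OC
Why: Directed ortho-metalation should occur only at the single C–H ortho to the chelating OMOM group (the competing C–H lies next to a weaker, flanked OMe), and Weinreb-amide acylation of 5 stops at the ketone because the tetrahedral chelate survives until work-up.

Step 4
Reactants: 6 1-[3,5-dimethoxy-2-(methoxymethoxy)-4-methylphenyl]ethan-1-one
Product: 8 1-[3,5-dimethoxy-2-(methoxymethoxy)-4-methylphenyl]ethenyl trifluoromethanesulfonate, via potassium enolate 7 (not isolated)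
Conditions: KHMDS, THF, −78 °C; then PhNTf2, −78 → 0 °C
Reagents that add atoms: N-phenylbis(trifluoromethanesulfonimide), O=S(=O)(N(c1ccccc1)S(=O)(=O)C(F)(F)F)C(F)(F)F
Why: Enol triflate formation: the methyl ketone has one enolisable side, and O-sulfonylation of enolate 7 should give the 1-arylvinyl triflate without touching the MOM or methyl ethers.

Step 5
Reactants: 8 1-[3,5-dimethoxy-2-(methoxymethoxy)-4-methylphenyl]ethenyl trifluoromethanesulfonate
Product: 9 2-{1-[3,5-dimethoxy-2-(methoxymethoxy)-4-methylphenyl]ethenyl}-4,4,5,5-tetramethyl-1,3,2-dioxaborolane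
Conditions: B2pin2, PdCl2(PPh3)2 (3 mol %), PPh3, KOPh, toluene, 50 °C
Reagents that add atoms: bis(pinacolato)diboron, CC1(C)OB(OC1(C)C)B1OC(C)(C)C(C)(C)O1
Why: Miyaura borylation of an alkenyl triflate (oxidative addition, phenoxide-assisted transmetalation with B2pin2, reductive elimination), in which the weak base KOPh should suppress Suzuki coupling of 9 with unreacted 8.

Step 6
Reactants: 10 4-methylpent-3-en-1-ol
Product: 11 4-methylpent-3-en-1-yl 2,4,6-triisopropylbenzoate
Conditions: 2,4,6-triisopropylbenzoyl chloride, Et3N, DMAP (cat.), CH2Cl2, 40 °C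
Reagents that add atoms: 2,4,6-triisopropylbenzoyl chloride, CC(C)c1cc(C(C)C)c(C(=O)Cl)c(C(C)C)c1
Why: DMAP-catalysed acylation of the primary alcohol gives a hindered ester that resists addition of s-BuLi, directs α-lithiation and is a good leaving group for the later 1,2-shift.

Step 7
Reactants: 11 4-methylpent-3-en-1-yl 2,4,6-triisopropylbenzoate; 9 2-{1-[3,5-dimethoxy-2-(methoxymethoxy)-4-methylphenyl]ethenyl}-4,4,5,5-tetramethyl-1,3,2-dioxaborolane
Product: 15 (S)-2-[3,5-dimethoxy-2-(methoxymethoxy)-4-methylphenyl]-6-methylhepta-1,5-dien-3-ol, via (R)-α-lithiated TIB ester 12 (not isolated), via lithium boronate complex 13 (not isolated), via (S)-allylic pinacol boronic ester 14 (not isolated)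
Conditions: s-BuLi, (+)-sparteine, Et2O, −78 °C; add 9, −78 °C → reflux; then NaOH, H2O2, THF, 0 °C → rt
Reagents that add atoms: hydrogen peroxide, OO
Why: s-BuLi/(+)-sparteine removes the pro-R hydrogen on the O–CH2 carbon of 11 (deprotonation directed by the ester carbonyl) to give the configurationally stable (R)-organolithium 12, which adds to boron of 9 with retention to give boronate 13; on warming, the 1-arylvinyl group migrates from boron to carbon anti-periplanar to the departing triisopropylbenzoate (1,2-metalate rearrangement, inversion at carbon) to give (S)-14, and alkaline H2O2 replaces boron by OH with retention. The closest known reaction type is the lithiation–borylation (Matteson-type homologation) of alkenyl pinacol boronic esters with sparteine-derived α-lithiated carbamates and hindered benzoates. No ring is closed. The new stereocentre is under reagent control by the chiral diamine, and (+)-sparteine is needed because the (−)-enantiomer would lead by the same retention/inversion/retention sequence to the (R)-alcohol. The step needs α-O lithiation instead of allylic deprotonation (secured by precomplexation of the base to the carbonyl at −78 °C), migration of the vinyl carbon instead of a pinacol oxygen (secured by the benzoate leaving group and the migratory aptitude of sp2 carbon), and oxidation of the allylic boronate without 1,3-transposition (the carbon-to-oxygen shift takes place at the α-carbon).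

Step 8
Reactants: 15 (S)-2-[3,5-dimethoxy-2-(methoxymethoxy)-4-methylphenyl]-6-methylhepta-1,5-dien-3-ol; 16 angelic acid, (Z)-2-methylbut-2-enoic acid
Product: 19 (S)-2-[3,5-dimethoxy-2-(methoxymethoxy)-4-methylphenyl]-6-methylhepta-1,5-dien-3-yl (Z)-2-methylbut-2-enoate, via angelic anhydride 17 (not isolated), via lithium alkoxide 18 (not isolated)
Conditions: 16, DCC, CH2Cl2, 0 °C → rt, filter; 15, LiHMDS, THF, −78 °C; add 17, −78 → 0 °C
Reagents that add atoms: none
Why: Acyl transfer from the symmetrical anhydride to the lithium alkoxide at low temperature, without DMAP or another nucleophilic catalyst that isomerises angelates to tiglates by conjugate addition–elimination, should give the (Z)-ester with the C3 configuration untouched because no bond to the stereocentre is broken.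

Step 9
Reactants: 19 (S)-2-[3,5-dimethoxy-2-(methoxymethoxy)-4-methylphenyl]-6-methylhepta-1,5-dien-3-yl (Z)-2-methylbut-2-enoate
Product: 21 (S)-2-(2,5-dihydroxy-3-methoxy-4-methylphenyl)-6-methylhepta-1,5-dien-3-yl (Z)-2-methylbut-2-enoate, via para-quinone 20 (not isolated)
Conditions: CAN, MeCN/H2O, 0 °C; then EtOAc, aq. Na2S2O4, rt, under Ar
Reagents that add atoms: water, O
Why: Oxidative dealkylation of the 1,4-dialkoxyarene by CAN (arene radical cation, ipso attack of water, loss of methanol and of the MOM hemiacetal) should give the 2-methoxy-para-quinone in preference to the ortho-quinone, and dithionite reduction of crude 20 then reveals both phenols under near-neutral conditions that avoid SN2′ closure to a benzofuran, acyl migration and angelate isomerisation.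

**Compound list**

1 | 2,4-dimethoxy-3-methylbenzaldehyde | COc1ccc(C=O)c(OC)c1C | starting material
2 | 2,4-dimethoxy-3-methylphenyl formate | COc1ccc(OC=O)c(OC)c1C | intermediate
3 | 2,4-dimethoxy-3-methylphenol | COc1ccc(O)c(OC)c1C | intermediate
4 | 2,4-dimethoxy-1-(methoxymethoxy)-3-methylbenzene | COCOc1ccc(OC)c(C)c1OC | intermediate
5 | [3,5-dimethoxy-2-(methoxymethoxy)-4-methylphenyl]lithium | [Li]c1cc(OC)c(C)c(OC)c1OCOC | intermediate
6 | 1-[3,5-dimethoxy-2-(methoxymethoxy)-4-methylphenyl]ethan-1-one | CC(=O)c1cc(OC)c(C)c(OC)c1OCOC | intermediate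
7 | potassium 1-[3,5-dimethoxy-2-(methoxymethoxy)-4-methylphenyl]ethen-1-olate | [K+].C=C([O-])c1cc(OC)c(C)c(OC)c1OCOC | intermediate
8 | 1-[3,5-dimethoxy-2-(methoxymethoxy)-4-methylphenyl]ethenyl trifluoromethanesulfonate | C=C(OS(=O)(=O)C(F)(F)F)c1cc(OC)c(C)c(OC)c1OCOC | intermediate
9 | 2-{1-[3,5-dimethoxy-2-(methoxymethoxy)-4-methylphenyl]ethenyl}-4,4,5,5-tetramethyl-1,3,2-dioxaborolane | C=C(B1OC(C)(C)C(C)(C)O1)c1cc(OC)c(C)c(OC)c1OCOC | intermediate
10 | 4-methylpent-3-en-1-ol | CC(C)=CCCO | starting material
11 | 4-methylpent-3-en-1-yl 2,4,6-triisopropylbenzoate | CC(C)=CCCOC(=O)c1c(C(C)C)cc(C(C)C)cc1C(C)C | intermediate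
12 | (R)-1-lithio-4-methylpent-3-en-1-yl 2,4,6-triisopropylbenzoate, as its (+)-sparteine complex | [Li][C@H](CC=C(C)C)OC(=O)c1c(C(C)C)cc(C(C)C)cc1C(C)C | intermediate
13 | lithium boronate from 12 and 9: boron bears the pinacol unit, the 1-arylvinyl group and the (R)-configured α-(triisopropylbenzoyloxy)alkyl group | [Li+].C=C(c1cc(OC)c(C)c(OC)c1OCOC)[B-]1(OC(C)(C)C(C)(C)O1)[C@H](CC=C(C)C)OC(=O)c1c(C(C)C)cc(C(C)C)cc1C(C)C | intermediate
14 | 2-{(S)-2-[3,5-dimethoxy-2-(methoxymethoxy)-4-methylphenyl]-6-methylhepta-1,5-dien-3-yl}-4,4,5,5-tetramethyl-1,3,2-dioxaborolane | C=C(c1cc(OC)c(C)c(OC)c1OCOC)[C@H](CC=C(C)C)B1OC(C)(C)C(C)(C)O1 | intermediate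
15 | (S)-2-[3,5-dimethoxy-2-(methoxymethoxy)-4-methylphenyl]-6-methylhepta-1,5-dien-3-ol | C=C(c1cc(OC)c(C)c(OC)c1OCOC)[C@H](CC=C(C)C)O | intermediate
16 | angelic acid, (Z)-2-methylbut-2-enoic acid | C/C=C(C)\C(=O)O | starting material
17 | angelic anhydride, (Z)-2-methylbut-2-enoic anhydride | C/C=C(C)\C(=O)OC(=O)/C(C)=C\C | intermediate
18 | lithium (S)-2-[3,5-dimethoxy-2-(methoxymethoxy)-4-methylphenyl]-6-methylhepta-1,5-dien-3-olate | [Li+].C=C(c1cc(OC)c(C)c(OC)c1OCOC)[C@H](CC=C(C)C)[O-] | intermediate
19 | (S)-2-[3,5-dimethoxy-2-(methoxymethoxy)-4-methylphenyl]-6-methylhepta-1,5-dien-3-yl (Z)-2-methylbut-2-enoate | C=C(c1cc(OC)c(C)c(OC)c1OCOC)[C@H](CC=C(C)C)OC(=O)/C(C)=C\C | intermediate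
20 | (S)-2-(5-methoxy-4-methyl-3,6-dioxocyclohexa-1,4-dien-1-yl)-6-methylhepta-1,5-dien-3-yl (Z)-2-methylbut-2-enoate | C=C(C1=CC(=O)C(C)=C(OC)C1=O)[C@H](CC=C(C)C)OC(=O)/C(C)=C\C | intermediate
21 | (S)-2-(2,5-dihydroxy-3-methoxy-4-methylphenyl)-6-methylhepta-1,5-dien-3-yl (Z)-2-methylbut-2-enoate | C=C(c1cc(O)c(C)c(OC)c1O)[C@H](CC=C(C)C)OC(=O)/C(C)=C\C | target

**Totals**

Total step count: 9. Longest linear sequence: 8 (steps 1–5, 7, 8 and 9, from 1).

**Steps most likely to fail, with fallbacks**

1. Step 9. The one-electron oxidant may attack the styrene or the prenyl alkene, may give some ortho-quinone, and the vinylquinone may decompose before it is reduced. The fallback replaces outer-sphere arene oxidation by acetal cleavage followed by a two-electron phenol oxidation. It sets out from 19: the MOM ether is cleaved with TMSOTf/2,2′-bipyridyl in CH2Cl2 at 0 °C and then water, to give (S)-2-(2-hydroxy-3,5-dimethoxy-4-methylphenyl)-6-methylhepta-1,5-dien-3-yl (Z)-2-methylbut-2-enoate F1. PhI(OAc)2 in MeCN/H2O at 0 °C should then oxidise this para-methoxyphenol through its aryloxy-iodane to quinone 20, where the route is rejoined with the dithionite reduction of step 9.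

2. Step 7. Allylic deprotonation or elimination of the homoallylic ester may compete with α-lithiation, the hindered 1-arylvinyl boronate may form the boronate complex or rearrange slowly, and reversible complex formation may erode the enantiomeric purity. The fallback forms the same bond by catalyst-controlled carbonyl addition. It sets out from enol triflate 8 and alcohol 10: Dess–Martin oxidation of 10 gives 4-methylpent-3-enal F2, which is used crude because it isomerises easily into conjugation. A catalytic asymmetric Nozaki–Hiyama–Kishi coupling of 8 with it (CrCl2 and NiCl2 catalysts, Mn, TMSCl, chiral sulfonamide ligand of the enantiomeric series that delivers the (S)-carbinol, MeCN, rt) should give alcohol 15 directly, where the route is rejoined.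

3. Step 8. The angeloyl group may isomerise to the tigloyl group during activation, and acylation of the hindered alkoxide may be slow. The fallback builds the (Z)-alkene on the ester instead of transferring it. It sets out from 15: esterification with 2-[bis(2,2,2-trifluoroethoxy)phosphoryl]propanoic acid (DCC, DMAP, CH2Cl2) gives (S)-2-[3,5-dimethoxy-2-(methoxymethoxy)-4-methylphenyl]-6-methylhepta-1,5-dien-3-yl 2-[bis(2,2,2-trifluoroethoxy)phosphoryl]propanoate F3 as a mixture of epimers at the phosphonate carbon. Still–Gennari olefination with acetaldehyde (KHMDS, 18-crown-6, THF, −78 °C) should then give the (Z)-2-methylbut-2-enoate 19, where the route is rejoined.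

**Further compounds**

F1 | step 9 | (S)-2-(2-hydroxy-3,5-dimethoxy-4-methylphenyl)-6-methylhepta-1,5-dien-3-yl (Z)-2-methylbut-2-enoate | C=C(c1cc(OC)c(C)c(OC)c1O)[C@H](CC=C(C)C)OC(=O)/C(C)=C\C
F2 | step 7 | 4-methylpent-3-enal | CC(C)=CCC=O
F3 | step 8 | (S)-2-[3,5-dimethoxy-2-(methoxymethoxy)-4-methylphenyl]-6-methylhepta-1,5-dien-3-yl 2-[bis(2,2,2-trifluoroethoxy)phosphoryl]propanoate | C=C(c1cc(OC)c(C)c(OC)c1OCOC)[C@H](CC=C(C)C)OC(=O)C(C)P(=O)(OCC(F)(F)F)OCC(F)(F)F
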